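You may have run the neighbour of this flask, with twice the enzyme and the same impurity; now you repeat the flask itself.

substrate 0.019 M; enzyme 0.0064 mol%; impurity 0.35 µM

    substrate + enzyme → target + enzyme, rate k1*[substrate]*[enzyme]/(1 + ([substrate]/Km1) + ([substrate]/Ksi1)^2) (Km1 = 41.5 mM, Ksi1 = 3.08 mM, k1 = 2.39 × 10⁵ /M/s)
    enzyme + impurity → spent catalyst (k2 = 2.97 × 10⁷ /M/s)

- the form that holds most of the catalyst when 10% of the substrate are converted (spent catalyst / enzyme)
- its share of the catalyst then

Watch how far the impurity gets before 10% of the substrate is converted. Both steps run on free enzyme, so enzyme cancels from their ratio. Let x be the fraction of substrate left and y the fraction of impurity left. Then ln y changes with ln x by the selectivity factor, step two's constant over step one's, 124, times the denominator of the rate law. Equal constants are the zero of the scale: there, the denominator's first term makes y follow x. My reckoning integrates each term down to the asked conversion: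

| Denominator term | Equal constants | This flask |
|---|---|---|
| constant | 0.105 | 13.0 |
| Km term | 0.0458 | 5.68 |
| Ksi term | 3.62 | 449 |
| sum | 3.77 | 468 |

Read the first row across. Its left entry has the impurity fall with the substrate, to 90.0% of its charge, but this flask's entry already passes the 4.61 that leaves a hundredth. Read down the columns. The Ksi term holds nearly all of the sum. The corner, 468, is the clearing number: minus ln y at the asked conversion. It lies far above that hundredth mark.

So I reckon y under a hundredth at the asked conversion, and the spent catalyst takes 28.8% of the catalyst charge. Enzyme keeps 71.2%. The forecast also says enzyme at 71.2%, with the impurity consumed early, “even with substrate inhibition”.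

The flask gives enzyme at 71.2%. At 50.0 min, enzyme still stands at 71.2% of its charge. For the neighbour with twice the enzyme, the clearing number reckons to the same 468, with no enzyme in its terms. By that reckoning its impurity takes the same amount of catalyst, and its free enzyme comes to 2.40 times this flask's. That run's rate factor is 2.40.

The rate constants were chosen freely; the flask was simulated.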